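**Plan**

- Retrosynthesis: cut the benzyl ester C–O bond on ring B (hydrogenolysis), then bonds C1–C2 and C5–C6 of ring A (Diels–Alder of an aryl oct-2-ynoate with 1,1-dimethoxy-3-(trimethylsilyloxy)buta-1,3-diene), then the depside acyl C–O bond (esterification with oct-2-ynoic acid), then the same two ring bonds of ring B.
- Enabling feature: ring A carries C2-OMe, C4-OH and C6-pentyl around the C1 carbonyl carbon, which is exactly the pattern this diene writes onto an oct-2-ynoate. Ring B has the same pattern, so the annulation is used twice.
- Forward order: the diene is made in three steps from acetyl chloride and 1,1-dichloroethene. Ring B arises by cycloaddition to benzyl oct-2-ynoate, its C4 phenol is acylated with the linear ynoic acid, ring A is grown on the finished ester, and the benzyl group is removed last.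
- Stereochemistry: the target has no stereocentre and no stereogenic double bond. The only selectivity to secure is the regiochemistry of the two cycloadditions, which follows from the polarisation of diene and ynoate.
- Remark on the chemistry: the diene is prepared once and used in steps 5 and 7; LDA is taken as the commercial solution.

Key step: step 7

**Route**

Step 1
Reactants: 1 acetyl chloride; 2 1,1-dichloroethene
Product: 4 4,4-dichlorobut-3-en-2-one, via 4,4,4-trichlorobutan-2-one 3 (not isolated)
Conditions: AlCl3 (1.1 equiv), CH2Cl2, 0 °C to rt; ice/aq. HCl; then distillation under reduced pressure (−HCl)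
Reagents that add atoms: none
Why: Friedel–Crafts-type acylation of an alkene, in which the acylium ion from 1 and AlCl3 adds to the CH2 terminus of 2 to give a chlorine-stabilised cation that takes up chloride, and the β-trichloromethyl ketone 3 then loses HCl easily on distillation because its α-hydrogens are acidic and the product is a conjugated enone.

Step 2
Reactants: 4 4,4-dichlorobut-3-en-2-one
Product: 6 4,4-dimethoxybut-3-en-2-one, via 4-chloro-4-methoxybut-3-en-2-one 5 (not isolated)
Conditions: NaOMe (2.2 equiv), MeOH, 0 °C to rt; filter; distil (no aqueous work-up)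
Reagents that add atoms: sodium methoxide, [Na+].[O-]C
Why: Two consecutive addition–elimination (vinylic substitution) reactions of methoxide at the β-carbon of the β,β-dichloroenone, each adduct being held as an enolate before chloride leaves, which is a standard way to an acylketene acetal.

Step 3
Reactants: 6 4,4-dimethoxybut-3-en-2-one
Product: 8 1,1-dimethoxy-3-(trimethylsilyloxy)buta-1,3-diene, via lithium dienolate 7 (not isolated)
Conditions: LDA (LiN(i-Pr)2, 1.1 equiv), THF, −78 °C; then TMSCl (1.2 equiv), −78 °C to rt; pentane, filter, distil
Reagents that add atoms: chlorotrimethylsilane, C[Si](C)(C)Cl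
Why: Kinetic deprotonation by LDA of the methyl group, the only enolisable position, should give the cross-conjugated lithium dienolate 7, which TMSCl traps on oxygen (silyl enol ether formation).

Step 4
Reactants: 9 oct-2-ynoic acid; 10 benzyl alcohol
Product: 11 benzyl oct-2-ynoate
Conditions: DCC (1.1 equiv), DMAP (5 mol%), CH2Cl2, 0 °C to rt
Reagents that add atoms: none
Why: Steglich esterification, in which DCC activates the acid and catalytic DMAP passes the acyl group to the primary alcohol at 0 °C, conditions under which a 3-alkyl-substituted ynoate is not attacked at its β-carbon.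

Step 5
Reactants: 11 benzyl oct-2-ynoate; 8 1,1-dimethoxy-3-(trimethylsilyloxy)buta-1,3-diene
Product: 14 benzyl 4-hydroxy-2-methoxy-6-pentylbenzoate, via cyclohexadiene cycloadduct 12 (not isolated), via aryl trimethylsilyl ether 13 (not isolated)
Conditions: 8 (2.5 equiv), neat, sealed tube, 130 °C; then 1 M aq. HCl, THF, rt
Reagents that add atoms: none
Why: Thermal Diels–Alder benzannulation of an alkyl 2-alkynoate with a 1,1-dialkoxy-3-silyloxybutadiene, a known reaction type, in which the CH2 terminus of 8 bonds to the pentyl-bearing β-carbon and the acetal carbon to the α-carbon, adduct 12 aromatises by loss of methanol, and dilute acid cleaves the aryl silyl ether 13 so that C2-OMe and C4-OH come out differentiated.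

Step 6
Reactants: 14 benzyl 4-hydroxy-2-methoxy-6-pentylbenzoate; 9 oct-2-ynoic acid
Product: 15 benzyl 2-methoxy-4-(oct-2-ynoyloxy)-6-pentylbenzoate
Conditions: 9 (1.2 equiv), DCC (1.3 equiv), DMAP (10 mol%), CH2Cl2, 0 °C to rt
Reagents that add atoms: none
Why: Steglich esterification of the unhindered C4 phenol of ring B with the linear ynoic acid, whose carbonyl is flanked only by an sp carbon and is therefore easy to attack, unlike the carbonyl of a 2,6-disubstituted benzoic acid.

Step 7
Reactants: 15 benzyl 2-methoxy-4-(oct-2-ynoyloxy)-6-pentylbenzoate; 8 1,1-dimethoxy-3-(trimethylsilyloxy)buta-1,3-diene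
Product: 18 benzyl 4-[(4-hydroxy-2-methoxy-6-pentylbenzoyl)oxy]-2-methoxy-6-pentylbenzoate, via ring A cyclohexadiene cycloadduct 16 (not isolated), via depside trimethylsilyl ether 17 (not isolated)
Conditions: 8 (3 equiv), toluene, 4 Å molecular sieves, 110 °C; then 0.5 M aq. HCl, THF, 0 °C
Reagents that add atoms: none
Why: The CH2 terminus of the diene, which carries the largest HOMO coefficient because the C3 silyloxy group and the two C1 methoxy groups all push electron density toward it, attacks the pentyl-bearing β-carbon of the aryl ynoate (future C6 of ring A) and the ketene acetal carbon then bonds to the α-carbon (future C1), so that bonds C5–C6 and C1–C2 form in a concerted but strongly asynchronous Diels–Alder reaction. The closest known reaction type is the thermal benzannulation of 1,1-dialkoxy-3-silyloxybutadienes with alkyl 2-alkynoates, and the aryl ester used here should lower the alkyne LUMO further. Ring A closes as a six-membered carbocycle in the (4+2) cycloaddition mode, both new bonds coming from one diene and one two-π component. Adduct 16 holds a geminal dimethoxy carbon para to a ring CH2 group and should lose methanol by 1,4-elimination to the arene 17, whose labile aryl silyl ether falls off in the mild acid work-up, so that C2-OMe and C4-OH emerge differentiated without a protecting-group step. No stereocentre is created; the step needs regioselectivity, secured by matching the nucleophilic CH2 terminus with the electrophilic β-carbon, and chemoselectivity for the alkyne over the two ester carbonyls, secured by the absence of any nucleophile or Lewis acid while the sieves and the excess silyl diene take up the liberated methanol. Because the depside C–O bond is already in place before ring A exists, the crowded 2,6-disubstituted carbonyl never has to be attacked.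

Step 8
Reactants: 18 benzyl 4-[(4-hydroxy-2-methoxy-6-pentylbenzoyl)oxy]-2-methoxy-6-pentylbenzoate
Product: 19 4-O-demethylplanaic acid (4-[(4-hydroxy-2-methoxy-6-pentylbenzoyl)oxy]-2-methoxy-6-pentylbenzoic acid)
Conditions: H2 (1 atm), 10% Pd/C, EtOAc, rt
Reagents that add atoms: none
Why: Hydrogenolysis of the benzylic C–O bond over palladium on carbon at ambient pressure should free the acid under neutral conditions that leave the aryl ester of the depside, the methyl ethers and both arenes untouched.

**Compound list**

1 | acetyl chloride | CC(=O)Cl | starting material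
2 | 1,1-dichloroethene | C=C(Cl)Cl | starting material
3 | 4,4,4-trichlorobutan-2-one | CC(=O)CC(Cl)(Cl)Cl | intermediate
4 | 4,4-dichlorobut-3-en-2-one | CC(=O)C=C(Cl)Cl | intermediate
5 | 4-chloro-4-methoxybut-3-en-2-one (double-bond geometry not defined, either isomer reacts on) | CC(=O)C=C(Cl)OC | intermediate
6 | 4,4-dimethoxybut-3-en-2-one | CC(=O)C=C(OC)OC | intermediate
7 | lithium 4,4-dimethoxybuta-1,3-dien-2-olate | [Li+].[O-]C(=C)C=C(OC)OC | intermediate
8 | 1,1-dimethoxy-3-(trimethylsilyloxy)buta-1,3-diene | COC(OC)=CC(=C)O[Si](C)(C)C | intermediate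
9 | oct-2-ynoic acid | CCCCCC#CC(=O)O | starting material
10 | benzyl alcohol | OCc1ccccc1 | starting material
11 | benzyl oct-2-ynoate | CCCCCC#CC(=O)OCc1ccccc1 | intermediate
12 | benzyl 6,6-dimethoxy-2-pentyl-4-(trimethylsilyloxy)cyclohexa-1,4-diene-1-carboxylate | CCCCCC1=C(C(=O)OCc2ccccc2)C(OC)(OC)C=C(O[Si](C)(C)C)C1 | intermediate
13 | benzyl 2-methoxy-6-pentyl-4-(trimethylsilyloxy)benzoate | CCCCCc1cc(O[Si](C)(C)C)cc(OC)c1C(=O)OCc1ccccc1 | intermediate
14 | benzyl 4-hydroxy-2-methoxy-6-pentylbenzoate | CCCCCc1cc(O)cc(OC)c1C(=O)OCc1ccccc1 | intermediate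
15 | benzyl 2-methoxy-4-(oct-2-ynoyloxy)-6-pentylbenzoate | CCCCCC#CC(=O)Oc1cc(CCCCC)c(C(=O)OCc2ccccc2)c(OC)c1 | intermediate
16 | 4-(benzyloxycarbonyl)-3-methoxy-5-pentylphenyl 6,6-dimethoxy-2-pentyl-4-(trimethylsilyloxy)cyclohexa-1,4-diene-1-carboxylate | CCCCCC1=C(C(=O)Oc2cc(CCCCC)c(C(=O)OCc3ccccc3)c(OC)c2)C(OC)(OC)C=C(O[Si](C)(C)C)C1 | intermediate
17 | benzyl 2-methoxy-4-{[2-methoxy-6-pentyl-4-(trimethylsilyloxy)benzoyl]oxy}-6-pentylbenzoate | CCCCCc1cc(OC(=O)c2c(CCCCC)cc(O[Si](C)(C)C)cc2OC)cc(OC)c1C(=O)OCc1ccccc1 | intermediate
18 | benzyl 4-[(4-hydroxy-2-methoxy-6-pentylbenzoyl)oxy]-2-methoxy-6-pentylbenzoate | CCCCCc1cc(OC(=O)c2c(CCCCC)cc(O)cc2OC)cc(OC)c1C(=O)OCc1ccccc1 | intermediate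
19 | 4-O-demethylplanaic acid | CCCCCc1cc(OC(=O)c2c(CCCCC)cc(O)cc2OC)cc(OC)c1C(=O)O | target

**Count and risks**

Total step count: 8. Longest linear sequence: 7 (steps 1, 2, 3, 5, 6, 7, 8); step 4 is a one-step side branch.

Steps most likely to fail:

1. Step 7. The cycloaddition to the internal ynoate may be slower than the thermal breakdown of the silyl diene, and methanol released on aromatisation may cleave the activated aryl ynoate ester by transesterification before ring A has formed. The fallback builds the depside link by classical acylation instead. It sets out from 14 and comes back to the route at 18. One portion of 14 would be silylated (TBSCl, imidazole, DMF) to benzyl 4-(tert-butyldimethylsilyloxy)-2-methoxy-6-pentylbenzoate F1. Hydrogenolysis (H2, 10% Pd/C, EtOAc) should then give 4-(tert-butyldimethylsilyloxy)-2-methoxy-6-pentylbenzoic acid F2. This acid would be condensed with a second portion of 14 through its mixed trifluoroacetic anhydride (TFAA, toluene, rt), the usual way to force a hindered benzoic acid onto a phenol, to give benzyl 4-{[4-(tert-butyldimethylsilyloxy)-2-methoxy-6-pentylbenzoyl]oxy}-2-methoxy-6-pentylbenzoate F3. Buffered fluoride (TBAF, AcOH, THF, 0 °C) should remove the silyl group and deliver 18.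

2. Step 5. Cycloaddition to the less activated alkyl ynoate may be too slow at temperatures the diene tolerates, so that diene decomposition and incomplete aromatisation take over. The fallback makes ring B from a preformed resorcylate. It sets out from benzyl alcohol 10 and comes back at 14. Commercial olivetolic acid F4 (2,4-dihydroxy-6-pentylbenzoic acid) would be esterified with 10 under Mitsunobu conditions (PPh3, DIAD, THF, 0 °C), where the far more acidic carboxyl group reacts ahead of the phenols, to give benzyl 2,4-dihydroxy-6-pentylbenzoate F5. The free C4 hydroxyl (the C2 hydroxyl is hydrogen-bonded to the ester) would be allylated selectively (allyl bromide, K2CO3, acetone) to benzyl 4-(allyloxy)-2-hydroxy-6-pentylbenzoate F6. Forcing methylation of the chelated hydroxyl (MeI, K2CO3, DMF, 50 °C) should give benzyl 4-(allyloxy)-2-methoxy-6-pentylbenzoate F7. Deallylation (Pd(PPh3)4 cat., morpholine, THF) would return 14.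

3. Step 1. Cationic polymerisation of 1,1-dichloroethene under AlCl3 and incomplete dehydrochlorination may leave an inseparable mixture. The fallback reaches the acylketene acetal by C-acylation of a ketene acetal. It sets out from acetyl chloride 1 and comes back at 6, bypassing 4 and step 2. Commercial 1,1-dimethoxyethene F8 would be acylated at its nucleophilic CH2 carbon with 1 in the presence of pyridine (CH2Cl2, 0 °C), and loss of the proton should give 6 directly.

**Further compounds**

F1 | step 7 | benzyl 4-(tert-butyldimethylsilyloxy)-2-methoxy-6-pentylbenzoate | CCCCCc1cc(O[Si](C)(C)C(C)(C)C)cc(OC)c1C(=O)OCc1ccccc1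
F2 | step 7 | 4-(tert-butyldimethylsilyloxy)-2-methoxy-6-pentylbenzoic acid | CCCCCc1cc(O[Si](C)(C)C(C)(C)C)cc(OC)c1C(=O)O
F3 | step 7 | benzyl 4-{[4-(tert-butyldimethylsilyloxy)-2-methoxy-6-pentylbenzoyl]oxy}-2-methoxy-6-pentylbenzoate | CCCCCc1cc(OC(=O)c2c(CCCCC)cc(O[Si](C)(C)C(C)(C)C)cc2OC)cc(OC)c1C(=O)OCc1ccccc1
F4 | step 5 | olivetolic acid (2,4-dihydroxy-6-pentylbenzoic acid, commercial) | CCCCCc1cc(O)cc(O)c1C(=O)O
F5 | step 5 | benzyl 2,4-dihydroxy-6-pentylbenzoate | CCCCCc1cc(O)cc(O)c1C(=O)OCc1ccccc1
F6 | step 5 | benzyl 4-(allyloxy)-2-hydroxy-6-pentylbenzoate | CCCCCc1cc(OCC=C)cc(O)c1C(=O)OCc1ccccc1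
F7 | step 5 | benzyl 4-(allyloxy)-2-methoxy-6-pentylbenzoate | CCCCCc1cc(OCC=C)cc(OC)c1C(=O)OCc1ccccc1
F8 | step 1 | 1,1-dimethoxyethene (commercial) | C=C(OC)OC
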